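The rate constants were set for the occasion; the result is computed.

The catalyst is single-handed, so it captured the two substrate forms at different rates while they interconverted beside it, and the four flasks differed in temperature.

| setting | Tuesday's | Thursday's | Friday's | Monday's |
|---|---|---|---|---|
| left-handed substrate | 16 mM | 16 mM | 16 mM | 16 mM |
| solid reagent | 17.6 mM | 17.6 mM | 17.6 mM | 17.6 mM |
| catalyst | 0.80 mM | 0.80 mM | 0.80 mM | 0.80 mM |
| right-handed substrate | 16 mM | 16 mM | 16 mM | 16 mM |
| temperature | 0 °C | −20 °C | −40 °C | 20 °C |
| time | 30 h | 30 h | 30 h | 30 h |

    left-handed substrate ⇌ right-handed substrate (k1 = 2.3 × 10⁻⁵ s⁻¹, Ea1 = 92.0 kJ mol⁻¹)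
    partner + catalyst + right-handed substrate → catalyst + right-handed product (k2 = 0.32 L² mol⁻² s⁻¹, Ea2 = 48.0 kJ mol⁻¹)
    partner + catalyst + left-handed substrate → catalyst + left-handed product (k3 = 0.73 L² mol⁻² s⁻¹, Ea3 = 43.0 kJ mol⁻¹)
    solid reagent ⇌ partner, rate k4*(cs4 - [partner]) while solid is left; crystals form when [partner] > cs4 (cs4 = 11 mM, k4 = 3.6 × 10⁻⁵ s⁻¹)
    (constants at −20 °C)

- catalyst is single-handed; left-handed substrate and right-handed substrate are mirror images of each other, charged as a racemate, each of them at the stated concentration
- as a solid, counted per litre of solution: solid reagent
- at −20 °C the constants are as listed, elsewhere as the activation energies make them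
- at the start none of the solid reagent is in solution
- an excess is the difference of the two amounts in percent of their sum
- an excess is below zero if the other one leads

* which flask leads in excess of left-handed product over right-handed product ("all alike" within 1.5 percentage points) (Tuesday's / Thursday's / Friday's / Monday's / all alike)
* excess of left-handed product over right-handed product at the end, Tuesday's
* excess of left-handed product over right-handed product at the end, Thursday's
* excess of left-handed product over right-handed product at the end, Friday's
* excess of left-handed product over right-handed product at the end, Monday's

- I took the ratio of the left-handed capture constant to the right-handed one as the selectivity factor, which on Friday's, at −40 °C, came to 2.80.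
- While [left-handed substrate] equals [right-handed substrate], the products form in that ratio, so the excess is the factor less one over the factor plus one. I called this the selectivity ceiling, and on Friday's it was 47.3%.
- The left-handed form is captured faster from a racemic start, so [left-handed substrate] stays at or below [right-handed substrate], and the ceiling bounds the excess from above. The same sum gave 39.0% for Thursday's, 31.4% for Tuesday's and 24.5% for Monday's.
- For a floor on Friday's, I reckoned with the racemisation stopped and [partner] held at its solubility, 11 mM, for the full 30 h, since it starts at zero and dissolves up to that level. Each form then decays pseudo-first-order, with 11.3% of the left-handed form consumed and 4.21% of the right-handed, which gives 45.8%.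
- That floor stood above the other ceilings, so I expected Friday's to lead.
- On Monday's the racemisation half-life was 38.7 s, far shorter than the run, so I put Monday's on its ceiling.
- The forecast named Friday's, with 31.2% for Tuesday's, 37.2% for Thursday's, 46.3% for Friday's and 24.5% for Monday's, holding for Friday's that “racemisation is nearly frozen”. Its Friday's value lay inside my bracket, though the low end of its range, 45.6%, stood below my floor.
- The simulation gave 31.2% for Tuesday's, 37.3% for Thursday's, 46.3% for Friday's and 24.5% for Monday's, so Friday's led and the forecast held on each. Friday's ended 1 percentage point under its ceiling.

The neighbour, a repeat of Friday's at −55 °C, took the same reckoning. Its selectivity factor was 3.34, so its ceiling was 53.9%, higher than Friday's 47.3%. In the sum with racemisation stopped and [partner] held at 11 mM, 2.58% of the left-handed form and 0.780% of the right-handed were consumed, a floor of 53.6%. The neighbour gave 53.7%, with 98% of its left-handed substrate still there.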